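## Structural features

The target is a daucane. A cyclopentane (C1–C2–C3–C4–C5) is fused across the C1–C5 bond to a cycloheptane (C5–C6–C7–C8–C9–C10–C1). C1 carries the angular methyl, C4 a tertiary hydroxyl and an isopropyl group, C6 the 3,4-dimethoxybenzoyloxy group, C8 a methyl, and C8–C9 an epoxide.

The six stereocentres are (1R,4R,5S,6S,8R,9S). C4, C5 and C6 are contiguous, C1 adjoins C5, and C8/C9 stand 1,3 to C6. The ring fusion is trans (H5 anti to the C1 methyl), the C4 hydroxyl lies on the face of the C1 methyl, and the C6 oxygen and the epoxide oxygen both lie on the face of H5.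

Fragile groups are the trisubstituted epoxide (acid, and transannular attack by the C4 hydroxyl from the opposite face), the tertiary alcohol (dehydration) and the aryl ester (nucleophiles, reductants). In intermediates with a C4 ketone, H5 is epimerisable and the C6 oxygen is β to the carbonyl.

The real difficulty is the quaternary C1 next to C5 at a trans five–seven ring fusion, flanked by oxygenated C4 and C6.

The feature exploited is that C4–C5–C1(CH3) maps onto the carbonyl, α- and β-carbon of 3-methylcyclopent-2-enone, and that C5 reaches C10 through the chain C6–C7–C8–C9. A C9=C10 alkene on that chain can add across C5=C1. The surplus C5–C9 bond is α,β to the C4 carbonyl and part of a cyclobutane, so it can be removed reductively, with its electrons ending in the C8=C9 double bond that the epoxide needs.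

## Logic of the disconnections

**21 ⇒ 19 + 20.** The acyl C–O bond at O6 is cut. The ester would not survive the organometallic and electron-transfer steps, so it is attached last. This removes the whole aromatic part and leaves a diol. The forward step must acylate the secondary C6 hydroxyl in the presence of the tertiary C4 hydroxyl and stay non-acidic for the epoxide.

**19 ⇒ 18.** Both oxirane C–O bonds (C8–O, C9–O) are cut. C8=C9 is homoallylic to the free C6 hydroxyl, which lies on the face the oxygen must enter. Two stereocentres and the most acid-sensitive group disappear. The forward step must be a hydroxyl-directed, syn-selective epoxidation that does not trigger transannular opening.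

**18 ⇒ 17 ⇒ 16.** The O6–Si bond is restored (protecting group), then the C4–CH(CH3)2 bond is cut. A C4 ketone is the natural acceptor and is the carbonyl the preceding fragmentation requires. The C4 stereocentre is removed. The forward step needs face-selective addition of a secondary alkyl nucleophile to a hindered, enolisable ketone without disturbing H5.

**16 ⇒ 14 (through 15).** The C5–H bond and the C8=C9 π bond are exchanged for a C5–C9 σ bond and a C8–OCH3 bond. C5–C9 is then a cyclobutane bond α,β to the C4 carbonyl, so electron transfer to the carbonyl can break it. The seven-membered ring is replaced by a five–four combination that is much easier to close, and the C8 configuration becomes irrelevant. The forward step must cleave C5–C9 and not C5–C1, reduce the C9 radical before it abstracts hydrogen, expel methoxide, and protonate C5 anti to the C1 methyl.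

**14 ⇒ 13.** C5–C9 and C1–C10 are cut, the two bonds of an intramolecular enone–alkene [2+2] cycloaddition. Two rings, the quaternary C1 and the stereocentres C1, C5 and C9 vanish, leaving a monocyclic enone with one controlling stereocentre (C6). The forward step needs straight regiochemistry and facial control by C6 alone.

**13 ⇒ 12 ⇒ 11 ⇒ 10.** The C4 carbonyl is masked as a dioxolane, O6–Si is removed, and the C6–H bond is cut (carbinol to ketone). The ketal permits carbanion chemistry at C5, and a C6 ketone lets a reagent set C6 independently of the racemic C8. The only centre needing absolute control becomes a prochiral ketone. The forward steps need an enantioselective 1,2-reduction that spares the vinyl group and a mild ketal hydrolysis.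

**10 ⇒ 2 + 8 (through 9).** C5–C6 is cut between a vinylic carbon (nucleophile after halogen–metal exchange) and an acyl carbon. The molecule splits into ring and chain halves of similar size. The forward step must stop at mono-addition and avoid enolisation and β-elimination of methoxide.

**8 ⇒ 7 ⇒ 6 ⇒ 3 + 4 (through 5).** The amide N–C(=O) bond, the O–CH3 bond at C8 and the C7–C8 bond are cut in turn. C7–C8 is an acetate-enolate-to-ketone bond. This reaches two bulk chemicals. The forward steps need 1,2-addition to an enone and O-methylation of a tertiary aldol without retro-aldol.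

**2 ⇒ 1.** The two ketal C–O bonds are cut. The forward step must keep the double bond in place.

## Other disconnections considered

**Alternative 1:** The seven-membered ring is unravelled to an arene.
- **Cut:** C5 is excised from between C6 and C1 (bonds C5–C6 and C5–C1). The six carbons C6–C7–C8–C9–C10–C1 become the ring of 1-methoxy-2,5-dimethylbenzene A1; its oxygen is the C6 oxygen and its methyls are the C8 and C1 methyls.
- **Forward key step:** Birch reduction of A1 gives diene A2. Dibromocarbene (CHBr3, KOt-Bu) adds to the enol-ether double bond to give cyclopropane A3, which opens with loss of bromide and of the O-methyl group to the bromo dienone A4.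
- **In favour:** two or three operations from a commodity arene give the seven-membered ring with the C6 oxygen, both methyl-bearing carbons, C8=C9 ready for epoxidation and a C5 bromide as a handle. There is no photochemistry and scale-up is easy.
- **Against:** A4 is achiral and flat, so all six stereocentres remain. The cyclopentane must be annulated across C5=C1, which means creating the quaternary C1 enantioselectively by conjugate addition to a β,β-disubstituted α-bromo dienone, then closing C4–C5, reducing C6 and establishing the trans fusion with no resident stereocentre to help. The skipped dienone may also drift into conjugation.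
- **Comparison:** on cost and speed to the seven-membered ring, alternative 1 is the better. On structure, the chosen plan is ahead because the ring-forming step also fixes C1 and C5 relative to C6. Mechanistically both rest on well-understood chemistry (carbene addition and electrocyclic opening versus triplet biradical). On overall step economy, the annulation and stereochemical work after A4 would probably cost more than the five steps that follow 14.

**Alternative 2:** A three-component assembly on the cyclopentane.
- **Cut:** C1–CH3 and C5–C6 are cut in one operation on 3-allylcyclopent-2-en-1-one A5 (allyl = C10–C9), with Me3Al as the methyl source and 3-methylbut-3-enal A6 as the C6–C7–C8 electrophile. C8=C9 would then come from ring-closing metathesis.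
- **Forward key step:** Cu(O2CC4H3S) (copper thiophene-2-carboxylate) with a chiral phosphoramidite catalyses conjugate transfer of methyl from Me3Al to A5. The aluminium enolate is trapped by A6 to give A7.
- **In favour:** the quaternary C1 is set by a catalyst. The aldol places C6 on C5 anti to the allyl group, which is the trans ring-fusion relationship; on this point alternative 2 is the better, since the chosen plan must win that relationship in an enolate protonation (step 10). It is also the better on step economy: metathesis of A7 (second-generation Grubbs catalyst) would lead directly to the free C6 carbinol corresponding to 16.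
- **Against:** enantioselective conjugate methylation of β-substituted cyclopentenones is ligand-sensitive and usually less selective than with six-membered enones. The C6 carbinol configuration rests only on the aldol transition state of an aluminium enolate with an unhindered β,γ-unsaturated aldehyde that isomerises easily. A7 can undergo retro-aldol.
- **Comparison:** from the bicyclic C4 ketone onward both plans are equal (isopropyl addition, epoxidation, acylation). The chosen plan is the more secure at C6 (reagent-controlled reduction of an isolated ketone) and forms the quaternary centre intramolecularly without a demanding asymmetric catalysis. Alternative 2 is shorter and better at C5.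

**Alternative 3:** Late delivery of the angular methyl.
- **Cut:** the C1–CH3 bond is cut on a preformed bicycle with a C1=C5 double bond. The carbon is tethered through silicon to the C4 oxygen in the bromomethylsilyl ether A8.
- **Forward key step:** Bu3SnH/AIBN converts A8 into an α-silyl radical that attacks C1 in the 6-endo sense (ring O–Si–CH2–C1–C5–C4). The C5 radical takes hydrogen from the stannane on the opposite face, giving the siloxane A9. Later protodesilylation would turn C1–CH2–Si into C1–CH3 and free the C4 hydroxyl.
- **In favour:** the tether guarantees the methyl cis to the C4 oxygen, and the trans fusion arises in the same step. On control of the C1/C4/C5 relative configuration this alternative is the equal or the better of the chosen plan, which needs two separate face-selective steps (10 and 11).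
- **Against:** the whole bicyclic skeleton with a tetrasubstituted alkene and the C4 quaternary carbinol must exist beforehand, so ring construction is not addressed. 6-endo attack creating a quaternary centre competes with 5-exo attack and with simple reduction of the radical. It needs stoichiometric tin, gives C6 as the wrong epimer (to be inverted later), and adds tether-on and tether-off operations.
- **Comparison:** structurally it forms one C–C bond and two stereocentres but no skeletal ring, whereas the chosen key step forms two C–C bonds, two rings and three stereocentres. Both are radical processes (chain versus photochemical biradical). On step economy alternative 3 is clearly the longer.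

Key step: step 9

Remark: C8 enters as a racemate in step 2 and becomes trigonal in step 10. Compounds 6, 7, 8 and 10 are therefore racemic and 11–14 are pairs of C8 epimers carried together; names show (RS) at that centre and SMILES leave it undefined.

Remark: descriptors given "in target numbering" use the C1–C10 locants defined under Structural features.

Remark: 3,4-dimethoxybenzoyl chloride (20) is taken as a purchased reagent.

## Steps

Step 1
Reactants: 1 2-bromo-3-methylcyclopent-2-en-1-one
Product: 2 6-bromo-7-methyl-1,4-dioxaspiro[4.4]non-6-ene
Conditions: HOCH2CH2OH, p-TsOH·H2O (cat.), benzene, reflux, Dean–Stark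
Reagents that add atoms: ethane-1,2-diol, OCCO
Why: Acid-catalysed ketalisation with azeotropic removal of water; the α-bromine keeps the double bond in its place, and the ketal masks the carbonyl for the halogen–lithium exchange of step 5.

Step 2
Reactants: 3 but-3-en-2-one; 4 ethyl bromoacetate
Product: 6 ethyl (3RS)-3-hydroxy-3-methylpent-4-enoate, via bromozinc ester enolate 5 (not isolated)
Conditions: Zn dust (Me3SiCl-activated), THF, 40 °C to reflux; aqueous work-up
Reagents that add atoms: none
Why: Reformatsky reaction; the zinc enolate adds 1,2 to the enone carbonyl and gives the tertiary allylic carbinol as a racemate, which is acceptable because C8 is erased in step 10.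

Step 3
Reactants: 6 ethyl (3RS)-3-hydroxy-3-methylpent-4-enoate
Product: 7 ethyl (3RS)-3-methoxy-3-methylpent-4-enoate
Conditions: MeOTf, 2,6-di-tert-butyl-4-methylpyridine, CH2Cl2, 0 °C to rt
Reagents that add atoms: methyl trifluoromethanesulfonate, COS(=O)(=O)C(F)(F)F
Why: O-Alkylation of the neutral hydroxyl by a hard methylating agent with a hindered pyridine as acid scavenger; no alkoxide is formed, so the retro-aldol and E1cB pathways of a tertiary β-hydroxy ester are avoided.

Step 4
Reactants: 7 ethyl (3RS)-3-methoxy-3-methylpent-4-enoate
Product: 8 (3RS)-N,3-dimethoxy-N,3-dimethylpent-4-enamide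
Conditions: MeNH(OMe)·HCl, i-PrMgCl, THF, −20 to 0 °C
Reagents that add atoms: N,O-dimethylhydroxylamine hydrochloride, CNOC.Cl
Why: Aminolysis of the ester by the chloromagnesium amide formed in the flask (direct Weinreb amide synthesis); the low temperature limits enolisation and loss of the β-methoxide.

Step 5
Reactants: 2 6-bromo-7-methyl-1,4-dioxaspiro[4.4]non-6-ene; 8 (3RS)-N,3-dimethoxy-N,3-dimethylpent-4-enamide
Product: 10 (3RS)-3-methoxy-3-methyl-1-(7-methyl-1,4-dioxaspiro[4.4]non-6-en-6-yl)pent-4-en-1-one, via vinyllithium 9 (not isolated)
Conditions: t-BuLi (2 equiv), THF, −78 °C; then 8, −78 to −20 °C; pH 7 buffer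
Reagents that add atoms: none
Why: Bromine–lithium exchange gives the α-keto vinyl anion equivalent, and its addition to the N-methoxy-N-methylamide stops at the chelated tetrahedral adduct, so the C5–C6 bond forms without over-addition and the ketone appears only on work-up.

Step 6
Reactants: 10 (3RS)-3-methoxy-3-methyl-1-(7-methyl-1,4-dioxaspiro[4.4]non-6-en-6-yl)pent-4-en-1-one
Product: 11 (1S,3RS)-3-methoxy-3-methyl-1-(7-methyl-1,4-dioxaspiro[4.4]non-6-en-6-yl)pent-4-en-1-ol
Conditions: (R)-2-methyl-CBS-oxazaborolidine [(R)-1-methyl-3,3-diphenyltetrahydro-1H,3H-pyrrolo[1,2-c][1,3,2]oxazaborole] (20 mol %), catecholborane, toluene, −78 °C; aq. NaOH work-up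
Reagents that add atoms: none
Why: Corey–Bakshi–Shibata reduction; the tetrasubstituted cyclopentenyl group is the large substituent and the CH2 group the small one, so the (R)-catalyst should deliver hydride to give the (S)-carbinol at C6, and catecholborane at −78 °C does not hydroborate the vinyl group.

Step 7
Reactants: 11 (1S,3RS)-3-methoxy-3-methyl-1-(7-methyl-1,4-dioxaspiro[4.4]non-6-en-6-yl)pent-4-en-1-ol
Product: 12 tert-butyl{[(1S,3RS)-3-methoxy-3-methyl-1-(7-methyl-1,4-dioxaspiro[4.4]non-6-en-6-yl)pent-4-en-1-yl]oxy}dimethylsilane
Conditions: TBSCl, imidazole, DMF, 40 °C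
Reagents that add atoms: tert-butyl(chloro)dimethylsilane, CC(C)(C)[Si](C)(C)Cl
Why: Imidazole-promoted silylation of the secondary allylic alcohol; the bulky ether is the steric control element of step 9 and rules out retro-aldol chemistry at the β-oxygenated ketone stage.

Step 8
Reactants: 12 tert-butyl{[(1S,3RS)-3-methoxy-3-methyl-1-(7-methyl-1,4-dioxaspiro[4.4]non-6-en-6-yl)pent-4-en-1-yl]oxy}dimethylsilane
Product: 13 2-[(1S,3RS)-1-{[tert-butyl(dimethyl)silyl]oxy}-3-methoxy-3-methylpent-4-en-1-yl]-3-methylcyclopent-2-en-1-one
Conditions: pyridinium p-toluenesulfonate (cat.), acetone–H2O, 40 °C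
Reagents that add atoms: water, O
Why: Mild acid-catalysed ketal hydrolysis, easy because the oxocarbenium ion is allylic; the silyl ether and the tertiary allylic methyl ether should survive pyridinium catalysis.

Step 9
Reactants: 13 2-[(1S,3RS)-1-{[tert-butyl(dimethyl)silyl]oxy}-3-methoxy-3-methylpent-4-en-1-yl]-3-methylcyclopent-2-en-1-one
Product: 14 (1S,5R,7R,8RS,10S)-10-{[tert-butyl(dimethyl)silyl]oxy}-8-methoxy-5,8-dimethyltricyclo[5.3.0.0(1,5)]decan-2-one (in target numbering 1R,5S,6S,9R with C8 as both epimers)
Conditions: hν (350 nm, Pyrex), degassed hexane, 0.01 M, rt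
Reagents that add atoms: none
Why: Excitation of the enone and intersystem crossing give the triplet, which bonds first from the α-carbon C5 to the internal alkene carbon C9 and leaves a 1,4-biradical (tertiary C1, primary C10) that collapses to the C1–C10 bond after spin inversion. The closest known reaction type is the intramolecular enone–alkene [2+2] photocycloaddition of 2-(pent-4-enyl)cycloalkenones to straight adducts. The cyclopentane C5–C6–C7–C8–C9 closes in the 5-exo mode (rule of five), helped by the gem-disubstituted C8, and the cyclobutane C1–C5–C9–C10 closes by biradical recombination, necessarily cis-fused to both five-membered rings. C5, C9 and C1 are therefore fixed relative to one another by ring strain alone. Their relation to C6 comes from allylic 1,3-strain: H6 eclipses the side of the C1 methyl, which puts C7 and the silyloxy group on opposite faces of the enone, so the alkene can reach C5 from one face only and the silyloxy group ends on the convex face, cis to C4. The step needs straight rather than crossed regiochemistry (secured by the three-atom tether on the α-carbon), face selectivity (secured by C6) and chemoselectivity (only the enone absorbs at 350 nm). Both C8 epimers should react in the same sense because the C8 substituents lie on the periphery of the forming cyclopentane.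

Step 10
Reactants: 14 (1S,5R,7R,8RS,10S)-10-{[tert-butyl(dimethyl)silyl]oxy}-8-methoxy-5,8-dimethyltricyclo[5.3.0.0(1,5)]decan-2-one
Product: 16 (3aR,8S,8aS)-8-{[tert-butyl(dimethyl)silyl]oxy}-3a,6-dimethyl-3,3a,4,7,8,8a-hexahydroazulen-1(2H)-one, via samarium enolate 15 (not isolated)
Conditions: SmI2 (2.2 equiv), THF–HMPA, −78 °C; then t-BuOH, −78 °C; pH 7 buffer
Reagents that add atoms: none
Why: Reductive fragmentation of a cyclobutyl ketone by divalent samarium: the ketyl cleaves the cyclobutane bond exocyclic to the cyclopentanone (C5–C9, the one that overlaps with the carbonyl π system), the C9 radical is reduced to the organosamarium and expels the β-methoxide so that both C8 epimers converge on C8=C9. The enolate should be protonated anti to the pseudo-axial C1 methyl to give the trans fusion, and the C6–O bond lies near the nodal plane of the enolate, which disfavours β-elimination.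

Step 11
Reactants: 16 (3aR,8S,8aS)-8-{[tert-butyl(dimethyl)silyl]oxy}-3a,6-dimethyl-3,3a,4,7,8,8a-hexahydroazulen-1(2H)-one
Product: 17 (3R,3aS,4S,8aR)-4-{[tert-butyl(dimethyl)silyl]oxy}-6,8a-dimethyl-3-(propan-2-yl)-1,2,3,3a,4,5,8,8a-octahydroazulen-3-ol
Conditions: i-PrMgCl, anhydrous CeCl3, THF, −78 to −40 °C; aqueous work-up
Reagents that add atoms: isopropylmagnesium chloride, CC(C)[Mg]Cl
Why: Organocerium addition (Imamoto conditions): the weakly basic reagent suppresses enolisation at C5 and β-hydride reduction, and it should approach C4 from the face of H5, away from the C5–C6 bond and the angular methyl, so the new hydroxyl ends cis to the C1 methyl.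

Step 12
Reactants: 17 (3R,3aS,4S,8aR)-4-{[tert-butyl(dimethyl)silyl]oxy}-6,8a-dimethyl-3-(propan-2-yl)-1,2,3,3a,4,5,8,8a-octahydroazulen-3-ol
Product: 18 (3R,3aS,4S,8aR)-6,8a-dimethyl-3-(propan-2-yl)-1,2,3,3a,4,5,8,8a-octahydroazulene-3,4-diol
Conditions: Bu4NF, THF, rt
Reagents that add atoms: none
Why: Fluoride-induced desilylation, neutral toward the tertiary alcohol and the trisubstituted alkene; it frees the homoallylic hydroxyl that directs step 13.

Step 13
Reactants: 18 (3R,3aS,4S,8aR)-6,8a-dimethyl-3-(propan-2-yl)-1,2,3,3a,4,5,8,8a-octahydroazulene-3,4-diol
Product: 19 (1R,4R,5S,6S,8R,9S)-8,9-epoxydaucane-4,6-diol (target numbering)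
Conditions: VO(acac)2 (5 mol %), t-BuOOH, CH2Cl2, 0 °C to rt
Reagents that add atoms: tert-butyl hydroperoxide, CC(C)(C)OO
Why: Hydroxyl-directed vanadium-catalysed epoxidation: the C6 homoallylic hydroxyl binds the metal peroxide and delivers oxygen to the face of C8=C9 syn to itself, which is also the face away from the angular methyl, setting C8 and C9 together.

Step 14
Reactants: 19 (1R,4R,5S,6S,8R,9S)-8,9-epoxydaucane-4,6-diol; 20 3,4-dimethoxybenzoyl chloride
Product: 21 (1R,4R,5S,6S,8R,9S)-8,9-epoxy-4-hydroxydaucan-6-yl 3,4-dimethoxybenzoate
Conditions: Et3N, 4-(dimethylamino)pyridine (cat.), CH2Cl2, 0 °C to rt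
Reagents that add atoms: none
Why: Acyl transfer catalysed by 4-(dimethylamino)pyridine to the secondary C6 hydroxyl; the tertiary C4 hydroxyl is inert under these conditions and the amine keeps the medium non-acidic, which protects the epoxide.

## Compound list

1 | 2-bromo-3-methylcyclopent-2-en-1-one | CC1=C(Br)C(=O)CC1 | starting material
2 | 6-bromo-7-methyl-1,4-dioxaspiro[4.4]non-6-ene | CC1=C(Br)C2(CC1)OCCO2 | intermediate
3 | but-3-en-2-one | CC(=O)C=C | starting material
4 | ethyl bromoacetate | CCOC(=O)CBr | starting material
5 | ethyl 2-(bromozincio)acetate (Reformatsky reagent) | CCOC(=O)C[Zn]Br | intermediate (not isolated)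
6 | ethyl (3RS)-3-hydroxy-3-methylpent-4-enoate | CCOC(=O)CC(C)(O)C=C | intermediate
7 | ethyl (3RS)-3-methoxy-3-methylpent-4-enoate | CCOC(=O)CC(C)(OC)C=C | intermediate
8 | (3RS)-N,3-dimethoxy-N,3-dimethylpent-4-enamide | CON(C)C(=O)CC(C)(OC)C=C | intermediate
9 | (7-methyl-1,4-dioxaspiro[4.4]non-6-en-6-yl)lithium | CC1=C([Li])C2(CC1)OCCO2 | intermediate (not isolated)
10 | (3RS)-3-methoxy-3-methyl-1-(7-methyl-1,4-dioxaspiro[4.4]non-6-en-6-yl)pent-4-en-1-one | CC1=C(C(=O)CC(C)(OC)C=C)C2(CC1)OCCO2 | intermediate
11 | (1S,3RS)-3-methoxy-3-methyl-1-(7-methyl-1,4-dioxaspiro[4.4]non-6-en-6-yl)pent-4-en-1-ol | CC1=C([C@@H](O)CC(C)(OC)C=C)C2(CC1)OCCO2 | intermediate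
12 | tert-butyl{[(1S,3RS)-3-methoxy-3-methyl-1-(7-methyl-1,4-dioxaspiro[4.4]non-6-en-6-yl)pent-4-en-1-yl]oxy}dimethylsilane | CC1=C([C@@H](O[Si](C)(C)C(C)(C)C)CC(C)(OC)C=C)C2(CC1)OCCO2 | intermediate
13 | 2-[(1S,3RS)-1-{[tert-butyl(dimethyl)silyl]oxy}-3-methoxy-3-methylpent-4-en-1-yl]-3-methylcyclopent-2-en-1-one | CC1=C([C@@H](O[Si](C)(C)C(C)(C)C)CC(C)(OC)C=C)C(=O)CC1 | intermediate
14 | (1S,5R,7R,8RS,10S)-10-{[tert-butyl(dimethyl)silyl]oxy}-8-methoxy-5,8-dimethyltricyclo[5.3.0.0(1,5)]decan-2-one | O=C1CC[C@]2(C)C[C@H]3C(C)(OC)C[C@H](O[Si](C)(C)C(C)(C)C)[C@@]123 | intermediate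
15 | diiodosamarium enolate of 16 (C4–O–SmI2, C4=C5; 1R,6S in target numbering) | CC(C)(C)[Si](C)(C)O[C@H]1CC(C)=CC[C@@]2(C)CCC(O[Sm](I)I)=C12 | intermediate (not isolated)
16 | (3aR,8S,8aS)-8-{[tert-butyl(dimethyl)silyl]oxy}-3a,6-dimethyl-3,3a,4,7,8,8a-hexahydroazulen-1(2H)-one | CC(C)(C)[Si](C)(C)O[C@H]1CC(C)=CC[C@@]2(C)CCC(=O)[C@H]12 | intermediate
17 | (3R,3aS,4S,8aR)-4-{[tert-butyl(dimethyl)silyl]oxy}-6,8a-dimethyl-3-(propan-2-yl)-1,2,3,3a,4,5,8,8a-octahydroazulen-3-ol | CC(C)(C)[Si](C)(C)O[C@H]1CC(C)=CC[C@@]2(C)CC[C@@](O)(C(C)C)[C@H]12 | intermediate
18 | (3R,3aS,4S,8aR)-6,8a-dimethyl-3-(propan-2-yl)-1,2,3,3a,4,5,8,8a-octahydroazulene-3,4-diol | O[C@H]1CC(C)=CC[C@@]2(C)CC[C@@](O)(C(C)C)[C@H]12 | intermediate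
19 | (1R,4R,5S,6S,8R,9S)-8,9-epoxydaucane-4,6-diol | O[C@H]1C[C@@]2(C)O[C@H]2C[C@@]2(C)CC[C@@](O)(C(C)C)[C@H]12 | intermediate
20 | 3,4-dimethoxybenzoyl chloride | COc1ccc(C(=O)Cl)cc1OC | starting material
21 | (1R,4R,5S,6S,8R,9S)-8,9-epoxy-4-hydroxydaucan-6-yl 3,4-dimethoxybenzoate | COc1ccc(C(=O)O[C@H]2C[C@@]3(C)O[C@H]3C[C@@]3(C)CC[C@@](O)(C(C)C)[C@H]23)cc1OC | target

## Step count and least certain steps

Total steps: 14. Longest linear sequence: 13 steps (steps 2–14, from 3 and 4 to 21). Step 1 is the side branch and joins at step 5.

**Step 9 (key step).** The likely failure is insufficient discrimination between the two enone faces, because the single C6 stereocentre has to override any bias from the uncontrolled C8 centre. Crossed addition and reversion of the 1,4-biradical are lesser drains.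
Fallback: replace steric control by a hydrogen-bonded tether conformation. Setting out from 11, the ketal is hydrolysed first (pyridinium p-toluenesulfonate, acetone–H2O) to the hydroxy enone F1. Irradiation of F1 at 350 nm in hexane, where the C6 hydroxyl should be hydrogen-bonded to the C4 carbonyl and hold the C6–O bond in the enone plane, should give the hydroxy photoadduct F2. Silylation (TBSOTf, 2,6-lutidine) returns the material to the route at 14.

**Step 10.** The likely failure is protonation of 15 on the C5 face that carries the C1 methyl, or epimerisation at C5 during work-up, giving the cis ring fusion. The two faces of C5 differ only by a methyl group against a ring methylene. Hydrogen abstraction by the C9 radical before its reduction is a second, smaller risk.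
Fallback: move from kinetic to thermodynamic control. Setting out from 14, whatever cis-fused ketone F3 forms in the fragmentation is isolated and equilibrated through its enol (DBU, toluene, rt) toward the epimer in which C4 and the C6 silyloxy group are anti on the seven-membered ring. The epimers are separated and F3 is recycled, coming back to the route at 16.

**Step 11.** The likely failure is enolisation of the hindered ketone (with scrambling of C5 on work-up) or β-hydride transfer from the secondary alkyl metal, which reduces C4 instead of alkylating it.
Fallback: install the three carbons as an sp2 nucleophile that cannot transfer hydride, then saturate it. Setting out from 16, CH2=C(CH3)MgBr/CeCl3 should give the isopropenyl carbinol F4. Hydrogenation with RhCl(PPh3)3 and H2, which distinguishes the 1,1-disubstituted alkene from the trisubstituted C8=C9, comes back to the route at 17.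

**Step 3.** The likely failure is slow O-alkylation of the hindered tertiary hydroxyl, leaving time for acid-promoted ionisation or elimination of the tertiary allylic alcohol.
Fallback: methylate as an alkoxide on a substrate whose retro-aldol leaving group is poorer. Setting out from 6, aminolysis (MeNH(OMe)·HCl, i-PrMgCl) gives the hydroxy amide F5. Williamson methylation (KH, MeI, THF, 0 °C) comes back to the route at 8.

**Step 5.** The likely failure is deprotonation of 8 at C7 by the hindered, basic vinyllithium, followed by loss of methoxide, instead of addition to the amide carbonyl.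
Fallback: use the more electrophilic aldehyde and adjust the oxidation level afterwards. Setting out from 7, i-Bu2AlH at −78 °C gives the aldehyde F6. Addition of 9 gives the carbinol F7 as a mixture at C6. Oxidation with Dess–Martin periodinane comes back to the route at 10.

## Further compounds

F1 | step 9 | 2-[(1S,3RS)-1-hydroxy-3-methoxy-3-methylpent-4-en-1-yl]-3-methylcyclopent-2-en-1-one | CC1=C([C@@H](O)CC(C)(OC)C=C)C(=O)CC1
F2 | step 9 | (1S,5R,7R,8RS,10S)-10-hydroxy-8-methoxy-5,8-dimethyltricyclo[5.3.0.0(1,5)]decan-2-one | O=C1CC[C@]2(C)C[C@H]3C(C)(OC)C[C@H](O)[C@@]123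
F3 | step 10 | (3aR,8S,8aR)-8-{[tert-butyl(dimethyl)silyl]oxy}-3a,6-dimethyl-3,3a,4,7,8,8a-hexahydroazulen-1(2H)-one (cis-fused C5 epimer of 16) | CC(C)(C)[Si](C)(C)O[C@H]1CC(C)=CC[C@@]2(C)CCC(=O)[C@@H]12
F4 | step 11 | (3S,3aS,4S,8aR)-4-{[tert-butyl(dimethyl)silyl]oxy}-6,8a-dimethyl-3-(prop-1-en-2-yl)-1,2,3,3a,4,5,8,8a-octahydroazulen-3-ol (same spatial arrangement at C4 as 17) | CC(C)(C)[Si](C)(C)O[C@H]1CC(C)=CC[C@@]2(C)CC[C@@](O)(C(C)=C)[C@H]12
F5 | step 3 | (3RS)-3-hydroxy-N-methoxy-N,3-dimethylpent-4-enamide | CON(C)C(=O)CC(C)(O)C=C
F6 | step 5 | (3RS)-3-methoxy-3-methylpent-4-enal | O=CCC(C)(OC)C=C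
F7 | step 5 | (1RS,3RS)-3-methoxy-3-methyl-1-(7-methyl-1,4-dioxaspiro[4.4]non-6-en-6-yl)pent-4-en-1-ol | CC1=C(C(O)CC(C)(OC)C=C)C2(CC1)OCCO2
A1 | alternative 1 | 1-methoxy-2,5-dimethylbenzene | COc1cc(C)ccc1C
A2 | alternative 1 | 1-methoxy-2,5-dimethylcyclohexa-1,4-diene | COC1=C(C)CC=C(C)C1
A3 | alternative 1 | 7,7-dibromo-1-methoxy-3,6-dimethylbicyclo[4.1.0]hept-3-ene | COC12CC(C)=CCC1(C)C2(Br)Br
A4 | alternative 1 | 2-bromo-3,6-dimethylcyclohepta-2,5-dien-1-one | CC1=CCC(C)=C(Br)C(=O)C1
A5 | alternative 2 | 3-allylcyclopent-2-en-1-one | C=CCC1=CC(=O)CC1
A6 | alternative 2 | 3-methylbut-3-enal | CC(=C)CC=O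
A7 | alternative 2 | (2S,3R)-3-allyl-2-[(1S)-1-hydroxy-3-methylbut-3-en-1-yl]-3-methylcyclopentan-1-one | C=CC[C@@]1(C)CCC(=O)[C@@H]1[C@@H](O)CC(C)=C
A8 | alternative 3 | C4 O-[(bromomethyl)dimethylsilyl] ether of the C1=C5 bicyclic alkene carrying the C4 isopropyl, the C8=C9 alkene and the C6-epimeric tert-butyldimethylsilyl ether | BrC[Si](C)(C)O[C@@]1(C(C)C)CCC2=C1[C@H](O[Si](C)(C)C(C)(C)C)CC(C)=CC2
A9 | alternative 3 | siloxane-bridged trans-fused bicycle with C1–CH2–Si and H5 on opposite faces (C6 epimer) | C[Si]1(C)O[C@@]2(C(C)C)CC[C@]3(C1)CC=C(C)C[C@@H](O[Si](C)(C)C(C)(C)C)[C@@H]23
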